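Readings and results are calculated for an exercise; scatter was added.

Time is not what this flask waits for. In the west run target reads 68.0 % at 6.00 min and 68.2 % at 12.0 min, and in the north-east run substrate is down to 1.2 % by 3.00 min, so the last reading of each run is a final yield.

| flask | substrate | gas phase | remark | time |
|---|---|---|---|---|
| west | 10 mM | 0.95 mM (held) | run made earlier |  |
| north-east | 40 mM | 0.95 mM (held) | run made earlier |  |
| flask | 20 mM | 0.95 mM (held) |  | 10 min |

| run | time / min | target / % | substrate / % |
|---|---|---|---|
| west | 1.00 | 46.2 | 24.3 |
| west | 2.00 | 63.1 | 5.8 |
| west | 3.00 | 67.3 | 1.1 |
| west | 6.00 | 68.0 | 0 |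
| west | 12.0 | 68.2 | 0 |
| north-east | 1.00 | 20.8 | 15.4 |
| north-east | 3.00 | 32.5 | 1.2 |
| north-east | 6.00 | 32.1 | 0 |
| north-east | 8.00 | 32.4 | 0 |
| north-east | 12.0 | 32.5 | 0.1 |

(scatter of a reading: 0.3 percentage points)

- the numbers in the tables scatter with a standard deviation of 0.3 percentage points
- at the start none of the gas phase is in solution

* how much target there is at 10 min, in percent of the substrate charged
* concentration of dissolved gas in solution at 1.0 min, in percent of saturation
* the change that raises the amount of target at 10 min, in percent of the substrate charged most ("none" if none brings more than 2 percentage points) (autumn / spring / none)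
* amount of target at 10 min, in percent of the substrate charged, after autumn

- autumn: doubling the saturation concentration of gas phase, all else as stated
- spring: doubling the transfer coefficient of the gas phase, all else as stated

Quadrupling the charge lowers the yield, so substrate concentration itself must be splitting the flow. Let S be the charge and Y the final target share. The even-split charge C is S multiplied by the ratio of target to non-target at the end, so that Y = C/(C + S). C is an empirical selectivity factor in concentration units; substrate falls during a batch, so C need not stay the same from charge to charge, and the two runs have to show how far it moves.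

The west run gives 21.4 mM and the north-east run 19.3 mM, close to each other though not within the scatter. Their mean is 20.4 mM, so this reckoning puts the 20 mM flask at 50.5 %.

The forecast says 51 %, 56 % of saturation at 1.0 min, autumn as the best change and 63 % after it: “Doubling kLa helps less”.

The flask gives 50.5 % at 10 min, 68.7 % of saturation at 1.0 min, and autumn as the best change, reaching 63.9 %.

    2 substrate → homo dimer (k = 0.620 M⁻¹ s⁻¹)
    substrate + dissolved gas → target (k = 26.1 M⁻¹ s⁻¹)
    gas phase ⇌ dissolved gas, rate k3*(csat - [dissolved gas]) (kL = 0.257 s⁻¹)
    substrate → side product (k = 0.00130 s⁻¹)

In this flask 44.6 % of the charge ends as homo dimer, each counted as two, and with that step struck out the answer is 90.3 %. The flask's own result returns C = 20.4 mM. At 50 mM the C from the two runs gives 29.0 %, while that neighbour flask stands at 27.4 %, which returns C = 18.9 mM.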